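The C6(O)–C7(=C11)–C8(O) array of the butenolide-fused ten-membered ring is treated as a latent dihydroxyacetone and traced back to an axially chiral allene C6=C7=C8. Double epoxidation gives a spirodiepoxide. Strain-release opening at propargylic C6 by 2-(diethoxyphosphoryl)acrylic acid forms the lactone O–C6 bond and unveils the C7 ketone and the C8 hydroxyl. Acetate conjugate addition then triggers an intramolecular Horner–Wadsworth–Emmons closure that forms C7=C11 and installs the C13 acetate, all in one flask. The ring C1–C10 is closed later by a Nozaki–Hiyama–Kishi reaction (C3–C4), followed by peripheral epoxidation and oxidation to the 1,3-dione.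

Key step: step 10

Remark (atom labels): ring carbons are C1–C10 (C1 = ketone carbon next to the methyl-bearing C10, C3 = ketone carbon next to the epoxide C4–C5, C6 = lactone O–CH, C7 = ring alkene carbon, C8 = acyloxy carbon); C11, C12, C13 = lactone α-carbon, carbonyl carbon and CH2OAc carbon; all intermediates keep these labels.

Remark (assumption): the ligand antipodes named in steps 1 and 6 are taken to be those that give the drawn configurations; if the sense of induction is opposite, the mirror-image ligand is used.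

Step 1
Reactants: 1 3-[(tert-butyldimethylsilyl)oxy]propan-1-ol; 2 but-3-en-2-yl acetate (racemic)
Product: 4 (3R,4S)-1-[(tert-butyldimethylsilyl)oxy]-4-methylhex-5-en-3-ol, via aldehyde 3 (not isolated)
Conditions: [Ir(cod)Cl]2 (2.5 mol%), (S)-SEGPHOS (5 mol%), 4-cyano-3-nitrobenzoic acid (10 mol%), Cs2CO3 (20 mol%), THF, 70 °C
Reagents that add atoms: none
Why: Krische anti-crotylation from the alcohol oxidation level: the cyclometallated iridium catalyst should dehydrogenate 1 to 3 and add its (E)-σ-crotyl ligand through a closed chair transition state, so the anti C1–OH/C10–Me relationship follows from the chair and the absolute configuration (C10 S, C1 R) from the SEGPHOS antipode.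

Step 2
Reactants: 4 homoallylic alcohol
Product: 5 (3S,4R)-4,6-bis[(tert-butyldimethylsilyl)oxy]-3-methylhex-1-ene
Conditions: TBSOTf, 2,6-lutidine, CH2Cl2, −78 → 0 °C
Reagents that add atoms: tert-butyldimethylsilyl trifluoromethanesulfonate, CC(C)(C)[Si](C)(C)OS(=O)(=O)C(F)(F)F
Why: O-silylation of the secondary alcohol with a silyl triflate, which leaves both stereocentres untouched.

Step 3
Reactants: 5 bis-silyl ether
Product: 7 (3S,4R)-4,6-bis[(tert-butyldimethylsilyl)oxy]-3-methylhexan-1-ol, via alkylborane 6 (not isolated)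
Conditions: 9-BBN, THF, 0 → 23 °C; then NaOH (aq), H2O2, 0 °C
Reagents that add atoms: hydrogen peroxide, OO
Why: Brown hydroboration–oxidation: the bulky borane adds anti-Markovnikov to the terminal alkene and the C–B bond is oxidised with retention, giving the primary alcohol at C8.

Step 4
Reactants: 7 primary alcohol
Product: 8 (3S,4R)-4,6-bis[(tert-butyldimethylsilyl)oxy]-3-methylhexanal
Conditions: Dess–Martin periodinane, NaHCO3, CH2Cl2, 0 → 23 °C
Reagents that add atoms: none
Why: Dess–Martin oxidation to the aldehyde under buffered conditions; the nearest stereocentre (C10) is β to the carbonyl and cannot epimerise.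

Step 5
Reactants: 9 1,4-dichlorobut-2-yne
Product: 11 penta-1,3-diyne, via sodium butadiynide 10 (not isolated)
Conditions: NaNH2 (3.1 equiv), liquid NH3, −40 °C; then MeI, −40 °C; product distilled into toluene and used as a solution
Reagents that add atoms: iodomethane, CI
Why: twofold 1,4-dehydrochlorination gives butadiyne, which is deprotonated in the same flask and C-methylated once (elimination–alkylation).

Step 6
Reactants: 8 aldehyde; 11 penta-1,3-diyne
Product: 12 (6R,8S,9R)-9,11-bis[(tert-butyldimethylsilyl)oxy]-8-methylundeca-2,4-diyn-6-ol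
Conditions: (S,S)-ProPhenol (20 mol%), Me2Zn (3 equiv), Ph3P=O (40 mol%), toluene, 4 °C
Reagents that add atoms: none
Why: zinc–ProPhenol-catalysed asymmetric alkynylation: the dinuclear zinc complex binds the aldehyde and the zinc diynide and delivers the diyne to one aldehyde face, so the C8 carbinol (R) is set by the ligand and not by the remote C10/C1 centres.

Step 7
Reactants: 12 diynol
Product: 15 (Ra,8S,9R)-9,11-bis[(tert-butyldimethylsilyl)oxy]-8-methylundeca-4,5-dien-2-yne, via sulfonylhydrazine 13 (not isolated), via diazene 14 (not isolated)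
Conditions: PPh3, DEAD, THF, −15 °C; then 2-nitrobenzenesulfonylhydrazide, −15 → 23 °C
Reagents that add atoms: none
Why: Myers allene synthesis: Mitsunobu displacement of the propargylic hydroxyl by the hydrazide nitrogen with inversion, loss of sulfinic acid and suprafacial retro-ene extrusion of N2 deliver hydrogen to C6 and transfer the C8 configuration stereospecifically to the C6=C7=C8 axis (Ra).

Step 8
Reactants: 16 tert-butyl 2-(diethoxyphosphoryl)acetate
Product: 19 tert-butyl 2-(diethoxyphosphoryl)acrylate, via Mannich base 17 (not isolated), via ammonium iodide 18 (not isolated)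
Conditions: NaH, THF, 0 °C; CH2=NMe2+ I−, 0 → 23 °C; then MeI, CH2Cl2, 23 °C; then NaHCO3 (aq), 23 °C
Reagents that add atoms: N,N-dimethylmethyleneiminium iodide (Eschenmoser's salt), C=[N+](C)C.[I-]
Why: Mannich methylenation: the phosphonoacetate anion adds to the iminium salt, and N-methylation followed by base-induced loss of trimethylamine gives the α-methylene ester.

Step 9
Reactants: 19 tert-butyl acrylate
Product: 20 2-(diethoxyphosphoryl)acrylic acid
Conditions: CF3CO2H, CH2Cl2, 0 → 23 °C; concentrated and used at once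
Reagents that add atoms: none
Why: acidolysis of the tert-butyl ester by loss of 2-methylpropene, under which the ethyl phosphonate esters and the acrylate are stable.

Step 10
Reactants: 15 allenyne; 20 2-(diethoxyphosphoryl)acrylic acid
Product: 24 [(5R)-4-[(1S,3S,4R)-4,6-bis[(tert-butyldimethylsilyl)oxy]-1-hydroxy-3-methylhexyl]-2-oxo-5-(prop-1-yn-1-yl)-2,5-dihydrofuran-3-yl]methyl acetate, via spirodiepoxide 21 (not isolated), via phosphonoacrylate ester 22 (not isolated), via acetate adduct 23 (not isolated)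
Conditions: DMDO (2.5 equiv, acetone), CHCl3, −40 → 0 °C; volatiles removed at 0 °C; 20 (1.3 equiv), CH2Cl2, −40 → 0 °C; then Bu4NOAc (2.5 equiv), MeCN, −20 → 0 °C
Reagents that add atoms: dimethyldioxirane, CC1(C)OO1; tetrabutylammonium acetate, CCCC[N+](CCCC)(CCCC)CCCC.CC(=O)[O-]
Why: DMDO should transfer oxygen to both π bonds of the allene, each from the face anti to the substituent on the distal allene carbon, to give spirodiepoxide 21 (closest known type: double epoxidation of 1,3-disubstituted allenes, two concerted oxygen-transfer closures of oxiranes). Acid 20 then opens 21 by backside attack at the propargylic carbon C6, a strain-release step that forms the O–C6 bond with inversion and lets the second oxirane collapse to the C7 ketone and the C8 hydroxyl with retention (closest known type: opening of allene spirodiepoxides by carboxylic acids to syn-α-acyloxy-α'-hydroxy ketones). Acetate adds to the 2-phosphonoacrylate of 22, and the phosphonate carbanion so formed attacks the C7 ketone in a 5-exo-trig closure and expels diethyl phosphate, which forms C7=C11, closes the butenolide and leaves the C13 acetate in place (closest known type: conjugate addition/intramolecular Horner–Wadsworth–Emmons reaction of 2-oxoalkyl 2-phosphonoacrylates). C6 and C8 are both controlled by the Ra axis of 15, since anti epoxidation followed by inversion at C6 and retention at C8 can only give the syn C6–O/C8–O pair of 37. The step needs attack at C6 and not at C8, facial control in both epoxidations, and olefination faster than enolisation at C6 or acyl shift to O8: C6 is the propargylically activated and less hindered terminus, the C8 side chain shields one face, and the carbanion arises next to the ketone by addition under near-neutral conditions, while loss of acetate from 23 merely regenerates 22 for recapture.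

Step 11
Reactants: 25 4-methylfuran-2(5H)-one
Product: 28 (Z)-4-[(tert-butyldiphenylsilyl)oxy]-3-methylbut-2-enoic acid, via sodium salt 26 (not isolated), via silyl ester 27 (not isolated)
Conditions: NaOH (1.0 equiv), H2O/THF, 0 → 23 °C; solvent removed; TBDPSCl (2.2 equiv), imidazole, DMF, 23 °C; then K2CO3, MeOH/THF/H2O, 0 °C; acidified to pH 5
Reagents that add atoms: sodium hydroxide, [Na+].[OH-]; tert-butyl(chloro)diphenylsilane, CC(C)(C)[Si](Cl)(c1ccccc1)c1ccccc1
Why: lactone saponification gives the hydroxy acid salt whose Z geometry is inherited from the ring, silylation of both oxygens prevents relactonisation, and only the labile silyl ester is cleaved by carbonate.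

Step 12
Reactants: 24 hydroxy butenolide; 28 side-chain acid
Product: 29 [(5R)-4-[(1S,3S,4R)-4,6-bis[(tert-butyldimethylsilyl)oxy]-1-{[(Z)-4-[(tert-butyldiphenylsilyl)oxy]-3-methylbut-2-enoyl]oxy}-3-methylhexyl]-2-oxo-5-(prop-1-yn-1-yl)-2,5-dihydrofuran-3-yl]methyl acetate
Conditions: EDC·HCl, DMAP (0.3 equiv), CH2Cl2, 0 °C
Reagents that add atoms: none
Why: Steglich esterification of the C8 hydroxyl (acyl–oxygen bond formation, so C8 keeps its configuration), run cold to spare the base-sensitive C6–H.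

Step 13
Reactants: 29 alkynyl ester
Product: 30 the C4 triethylsilyl alkene: as 29 but with a 5-[(E)-2-(triethylsilyl)prop-1-en-1-yl] group on the furanone in place of propynyl
Conditions: PtCl2 (5 mol%), XPhos (10 mol%), Et3SiH (1.5 equiv), THF, 50 °C
Reagents that add atoms: triethylsilane, CC[SiH](CC)CC
Why: platinum-catalysed syn-hydrosilylation of the internal alkyne, in which silicon should go to C4, the carbon remote from the electron-withdrawing propargylic lactone oxygen and next to the small methyl group, giving the E-vinylsilane.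

Step 14
Reactants: 30 vinylsilane
Product: 31 the C4 iodide: as 29 but with a 5-[(E)-2-iodoprop-1-en-1-yl] group on the furanone
Conditions: N-iodosuccinimide (1.3 equiv), 2,6-lutidine (0.5 equiv), (CF3)2CHOH, 0 °C
Reagents that add atoms: N-iodosuccinimide, O=C1CCC(=O)N1I
Why: iododesilylation by ipso attack of iodonium on the vinylsilane through a β-silyl cation, which replaces silicon by iodine with retention of the E geometry.

Step 15
Reactants: 31 vinyl iodide
Product: 32 the C1,C3-diol: as 31 but with a (1S,3S,4R)-4,6-dihydroxy-3-methylhexyl chain (C8 ester kept)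
Conditions: HF (48% aq), MeCN, 0 → 23 °C
Reagents that add atoms: none
Why: acidic fluoride cleaves the two tert-butyldimethylsilyl ethers at C1 and C3, while the far more acid-stable tert-butyldiphenylsilyl ether, the acetate and the vinyl iodide should persist.

Step 16
Reactants: 32 diol
Product: 33 the C3 aldehyde: as 32 but with a (1S,3S,4R)-4-hydroxy-3-methyl-6-oxohexyl chain
Conditions: TEMPO (0.2 equiv), PhI(OAc)2 (1.2 equiv), CH2Cl2, 23 °C
Reagents that add atoms: none
Why: oxoammonium (TEMPO) oxidation is selective for the primary C3 alcohol over the hindered secondary C1 alcohol and gives the β-hydroxy aldehyde, which is used without delay.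

Step 17
Reactants: 33 iodo aldehyde
Product: 34 (4E)-13-acetoxy-1,3-dihydroxy-8-{[(Z)-4-[(tert-butyldiphenylsilyl)oxy]-3-methylbut-2-enoyl]oxy}germacra-4,7(11)-dien-12,6-olide (C1 R; C6 and C8 and C10 as in 37; C3 both epimers)
Conditions: CrCl2 (15 equiv), NiCl2 (0.1 equiv), DMSO/THF 3:1, 2 mM, 23 °C
Reagents that add atoms: none
Why: intramolecular Nozaki–Hiyama–Kishi reaction: nickel inserts into the C4–I bond, transmetallation gives a vinylchromium species that keeps the E geometry and adds chemoselectively to the C3 aldehyde at high dilution to close the ten-membered ring; the new C3 carbinol is oxidised later, so its configuration is immaterial.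

Step 18
Reactants: 34 macrocyclic diene diol
Product: 35 the 4,5-epoxide of 34 (C4 and C5 as in 37)
Conditions: mCPBA (1.2 equiv), NaHCO3, CH2Cl2, 0 °C
Reagents that add atoms: 3-chloroperoxybenzoic acid, O=C(OO)c1cccc(Cl)c1
Why: Prilezhaev epoxidation of the only electron-rich alkene (C4=C5): in the E-cyclodecene the ring blocks the inner face and, with H6 eclipsing the alkene to avoid A1,3 strain with the C4 methyl, the exposed face is the one syn to the C6–O bond, which should give the trans 4,5-epoxide with C4 and C5 as in 37.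

Step 19
Reactants: 35 epoxy diol
Product: 36 the tert-butyldiphenylsilyl ether of 37
Conditions: Dess–Martin periodinane (3 equiv), NaHCO3, CH2Cl2, 0 → 23 °C
Reagents that add atoms: none
Why: Dess–Martin oxidation of both secondary alcohols (C1 and the epoxy carbinol C3) gives the 1,3-dione under buffered, non-basic conditions that should spare the epoxide and the C10 stereocentre.

Step 20
Reactants: 36 silyl ether
Product: 37 (4S,5R,6S,8S,10S)-13-acetoxy-4,5-epoxy-8-{[(Z)-4-hydroxy-3-methylbut-2-enoyl]oxy}-1,3-dioxogermacr-7(11)-en-12,6-olide (CNP0295642.1)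
Conditions: HF·pyridine, pyridine, THF, 0 → 23 °C
Reagents that add atoms: none
Why: buffered fluoride-mediated desilylation of the primary allylic silyl ether under weakly acidic conditions that should leave the epoxy ketone, the β-diketone, the allylic acetate and the Z-hydroxy enoate intact.

Compound list

1 | 3-[(tert-butyldimethylsilyl)oxy]propan-1-ol | OCCCO[Si](C)(C)C(C)(C)C | starting material
2 | but-3-en-2-yl acetate (racemic) | CC(OC(C)=O)C=C | starting material
3 | 3-[(tert-butyldimethylsilyl)oxy]propanal | O=CCCO[Si](C)(C)C(C)(C)C | intermediate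
4 | (3R,4S)-1-[(tert-butyldimethylsilyl)oxy]-4-methylhex-5-en-3-ol | C=C[C@H](C)[C@H](O)CCO[Si](C)(C)C(C)(C)C | intermediate
5 | (3S,4R)-4,6-bis[(tert-butyldimethylsilyl)oxy]-3-methylhex-1-ene | C=C[C@H](C)[C@H](O[Si](C)(C)C(C)(C)C)CCO[Si](C)(C)C(C)(C)C | intermediate
6 | 9-[(3S,4R)-4,6-bis[(tert-butyldimethylsilyl)oxy]-3-methylhexyl]-9-borabicyclo[3.3.1]nonane | C1CC2CCCC(C1)B2CC[C@H](C)[C@H](O[Si](C)(C)C(C)(C)C)CCO[Si](C)(C)C(C)(C)C | intermediate
7 | (3S,4R)-4,6-bis[(tert-butyldimethylsilyl)oxy]-3-methylhexan-1-ol | OCC[C@H](C)[C@H](O[Si](C)(C)C(C)(C)C)CCO[Si](C)(C)C(C)(C)C | intermediate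
8 | (3S,4R)-4,6-bis[(tert-butyldimethylsilyl)oxy]-3-methylhexanal | O=CC[C@H](C)[C@H](O[Si](C)(C)C(C)(C)C)CCO[Si](C)(C)C(C)(C)C | intermediate
9 | 1,4-dichlorobut-2-yne | ClCC#CCCl | starting material
10 | sodium buta-1,3-diyn-1-ide | [Na+].[C-]#CC#C | intermediate
11 | penta-1,3-diyne | CC#CC#C | intermediate
12 | (6R,8S,9R)-9,11-bis[(tert-butyldimethylsilyl)oxy]-8-methylundeca-2,4-diyn-6-ol | CC#CC#C[C@H](O)C[C@H](C)[C@H](O[Si](C)(C)C(C)(C)C)CCO[Si](C)(C)C(C)(C)C | intermediate
13 | N-[(6S,8S,9R)-9,11-bis[(tert-butyldimethylsilyl)oxy]-8-methylundeca-2,4-diyn-6-yl]-2-nitrobenzenesulfonohydrazide | CC#CC#C[C@@H](N(N)S(=O)(=O)c1ccccc1[N+](=O)[O-])C[C@H](C)[C@H](O[Si](C)(C)C(C)(C)C)CCO[Si](C)(C)C(C)(C)C | intermediate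
14 | [(6S,8S,9R)-9,11-bis[(tert-butyldimethylsilyl)oxy]-8-methylundeca-2,4-diyn-6-yl]diazene | CC#CC#C[C@@H](N=N)C[C@H](C)[C@H](O[Si](C)(C)C(C)(C)C)CCO[Si](C)(C)C(C)(C)C | intermediate
15 | (Ra,8S,9R)-9,11-bis[(tert-butyldimethylsilyl)oxy]-8-methylundeca-4,5-dien-2-yne | CC#CC([H])=[C@]=C([H])C[C@H](C)[C@H](O[Si](C)(C)C(C)(C)C)CCO[Si](C)(C)C(C)(C)C | intermediate
16 | tert-butyl 2-(diethoxyphosphoryl)acetate | CCOP(=O)(OCC)CC(=O)OC(C)(C)C | starting material
17 | tert-butyl 2-(diethoxyphosphoryl)-3-(dimethylamino)propanoate | CCOP(=O)(OCC)C(CN(C)C)C(=O)OC(C)(C)C | intermediate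
18 | 3-(tert-butoxy)-2-(diethoxyphosphoryl)-N,N,N-trimethyl-3-oxopropan-1-aminium iodide | CCOP(=O)(OCC)C(C[N+](C)(C)C)C(=O)OC(C)(C)C.[I-] | intermediate
19 | tert-butyl 2-(diethoxyphosphoryl)acrylate | C=C(C(=O)OC(C)(C)C)P(=O)(OCC)OCC | intermediate
20 | 2-(diethoxyphosphoryl)acrylic acid | C=C(C(=O)O)P(=O)(OCC)OCC | intermediate
21 | 2-[(2S,3R)-3,5-bis[(tert-butyldimethylsilyl)oxy]-2-methylpentyl]-5-(prop-1-yn-1-yl)-1,4-dioxaspiro[2.2]pentane (spirodiepoxide of 15; each oxygen anti to the distal substituent) | CC#C[C@@H]1O[C@@]12O[C@H]2C[C@H](C)[C@H](O[Si](C)(C)C(C)(C)C)CCO[Si](C)(C)C(C)(C)C | intermediate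
22 | (4R,6S,8S,9R)-9,11-bis[(tert-butyldimethylsilyl)oxy]-6-hydroxy-8-methyl-5-oxoundec-2-yn-4-yl 2-(diethoxyphosphoryl)acrylate | C=C(C(=O)O[C@H](C#CC)C(=O)[C@@H](O)C[C@H](C)[C@H](O[Si](C)(C)C(C)(C)C)CCO[Si](C)(C)C(C)(C)C)P(=O)(OCC)OCC | intermediate
23 | (4R,6S,8S,9R)-9,11-bis[(tert-butyldimethylsilyl)oxy]-6-hydroxy-8-methyl-5-oxoundec-2-yn-4-yl 3-acetoxy-2-(diethoxyphosphoryl)propanoate (both epimers at the phosphonate carbon) | CC(=O)OCC(C(=O)O[C@H](C#CC)C(=O)[C@@H](O)C[C@H](C)[C@H](O[Si](C)(C)C(C)(C)C)CCO[Si](C)(C)C(C)(C)C)P(=O)(OCC)OCC | intermediate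
24 | [(5R)-4-[(1S,3S,4R)-4,6-bis[(tert-butyldimethylsilyl)oxy]-1-hydroxy-3-methylhexyl]-2-oxo-5-(prop-1-yn-1-yl)-2,5-dihydrofuran-3-yl]methyl acetate | CC(=O)OCC1=C([C@@H](O)C[C@H](C)[C@H](O[Si](C)(C)C(C)(C)C)CCO[Si](C)(C)C(C)(C)C)[C@@H](C#CC)OC1=O | intermediate
25 | 4-methylfuran-2(5H)-one | CC1=CC(=O)OC1 | starting material
26 | sodium (Z)-4-hydroxy-3-methylbut-2-enoate | [Na+].[O-]C(=O)/C=C(/C)CO | intermediate
27 | tert-butyldiphenylsilyl (Z)-4-[(tert-butyldiphenylsilyl)oxy]-3-methylbut-2-enoate | CC(C)(C)[Si](OC(=O)/C=C(/C)CO[Si](c1ccccc1)(c1ccccc1)C(C)(C)C)(c1ccccc1)c1ccccc1 | intermediate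
28 | (Z)-4-[(tert-butyldiphenylsilyl)oxy]-3-methylbut-2-enoic acid | OC(=O)/C=C(/C)CO[Si](c1ccccc1)(c1ccccc1)C(C)(C)C | intermediate
29 | [(5R)-4-[(1S,3S,4R)-4,6-bis[(tert-butyldimethylsilyl)oxy]-1-{[(Z)-4-[(tert-butyldiphenylsilyl)oxy]-3-methylbut-2-enoyl]oxy}-3-methylhexyl]-2-oxo-5-(prop-1-yn-1-yl)-2,5-dihydrofuran-3-yl]methyl acetate | CC(=O)OCC1=C([C@@H](OC(=O)/C=C(/C)CO[Si](c2ccccc2)(c2ccccc2)C(C)(C)C)C[C@H](C)[C@H](O[Si](C)(C)C(C)(C)C)CCO[Si](C)(C)C(C)(C)C)[C@@H](C#CC)OC1=O | intermediate
30 | as 29 with 5-[(E)-2-(triethylsilyl)prop-1-en-1-yl] in place of propynyl (silicon on C4, trans to C6) | CC(=O)OCC1=C([C@@H](OC(=O)/C=C(/C)CO[Si](c2ccccc2)(c2ccccc2)C(C)(C)C)C[C@H](C)[C@H](O[Si](C)(C)C(C)(C)C)CCO[Si](C)(C)C(C)(C)C)[C@@H](/C=C(/[Si](CC)(CC)CC)C)OC1=O | intermediate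
31 | as 29 with 5-[(E)-2-iodoprop-1-en-1-yl] in place of propynyl (iodine on C4, trans to C6) | CC(=O)OCC1=C([C@@H](OC(=O)/C=C(/C)CO[Si](c2ccccc2)(c2ccccc2)C(C)(C)C)C[C@H](C)[C@H](O[Si](C)(C)C(C)(C)C)CCO[Si](C)(C)C(C)(C)C)[C@@H](/C=C(/I)C)OC1=O | intermediate
32 | C1,C3-diol of 31 [(1S,3S,4R)-4,6-dihydroxy-3-methylhexyl chain; C8 ester and vinyl iodide kept] | CC(=O)OCC1=C([C@@H](OC(=O)/C=C(/C)CO[Si](c2ccccc2)(c2ccccc2)C(C)(C)C)C[C@H](C)[C@H](O)CCO)[C@@H](/C=C(/I)C)OC1=O | intermediate
33 | C3 aldehyde of 32 [(1S,3S,4R)-4-hydroxy-3-methyl-6-oxohexyl chain] | CC(=O)OCC1=C([C@@H](OC(=O)/C=C(/C)CO[Si](c2ccccc2)(c2ccccc2)C(C)(C)C)C[C@H](C)[C@H](O)CC=O)[C@@H](/C=C(/I)C)OC1=O | intermediate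
34 | (4E)-13-acetoxy-1,3-dihydroxy-8-{[(Z)-4-[(tert-butyldiphenylsilyl)oxy]-3-methylbut-2-enoyl]oxy}germacra-4,7(11)-dien-12,6-olide (C1 R; C6, C8, C10 as in 37; C3 both epimers) | CC(=O)OCC1=C2[C@@H](OC(=O)/C=C(/C)CO[Si](c4ccccc4)(c4ccccc4)C(C)(C)C)C[C@H](C)[C@H](O)CC(O)/C(C)=C/[C@H]2OC1=O | intermediate
35 | 4,5-epoxide of 34 (C4, C5 as in 37; C3 both epimers) | CC(=O)OCC1=C2[C@@H](OC(=O)/C=C(/C)CO[Si](c4ccccc4)(c4ccccc4)C(C)(C)C)C[C@H](C)[C@H](O)CC(O)[C@@]3(C)O[C@@H]3[C@H]2OC1=O | intermediate
36 | tert-butyldiphenylsilyl ether of 37 at the side-chain hydroxyl | CC(=O)OCC1=C2[C@@H](OC(=O)/C=C(/C)CO[Si](c4ccccc4)(c4ccccc4)C(C)(C)C)C[C@H](C)C(=O)CC(=O)[C@@]3(C)O[C@@H]3[C@H]2OC1=O | intermediate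
37 | (4S,5R,6S,8S,10S)-13-acetoxy-4,5-epoxy-8-{[(Z)-4-hydroxy-3-methylbut-2-enoyl]oxy}-1,3-dioxogermacr-7(11)-en-12,6-olide (CNP0295642.1) | CC(=O)OCC1=C2[C@@H](OC(=O)/C=C(/C)CO)C[C@H](C)C(=O)CC(=O)[C@@]3(C)O[C@@H]3[C@H]2OC1=O | target

Total step count: 20 (16 on the main line plus steps 5, 8, 9 and 11 for the three building blocks).
Longest linear sequence: 16 steps (1, 2, 3, 4, 6, 7, 10, 12, 13, 14, 15, 16, 17, 18, 19, 20) from 1.

Steps most likely to fail

Step 10. After acid 20 has opened spirodiepoxide 21, acetate may add too slowly to the phosphonoacrylate of 22, so that oligomerisation of this acceptor, shift of the acyl group from O6 to O8, or base-induced isomerisation at the propargylic C6–H outruns the olefination. The fallback sets out from 15 and comes back at 29. It keeps the one-flask formation of the O–C6 and C7=C11 bonds but uses an alkoxide as the conjugate donor, for which this addition/olefination tandem is established, and exchanges the ether for the acetate afterwards. 15 is taken to 22 as before; 4-methoxybenzyl alcohol, DBU and LiCl in MeCN at 0 °C should then give [(5R)-4-[(1S,3S,4R)-4,6-bis[(tert-butyldimethylsilyl)oxy]-1-hydroxy-3-methylhexyl]-3-{[(4-methoxybenzyl)oxy]methyl}-5-(prop-1-yn-1-yl)furan-2(5H)-one] F1. Steglich esterification with 28 (EDC·HCl, DMAP, CH2Cl2, 0 °C) gives the C8 ester of F1 F2. DDQ in CH2Cl2/pH 7 buffer frees the C13 alcohol F3, and Ac2O/pyridine gives 29.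

Step 17. Intermolecular coupling to oligomers or protodeiodination of the vinylchromium species may win over closure of the strained ten-membered ring. The fallback sets out from 29 and comes back at 34. It forms the same C3–C4 bond by nickel-catalysed reductive alkyne–aldehyde cyclisation, without the vinyl iodide. Aqueous HF in MeCN removes the two tert-butyldimethylsilyl groups of 29 to give the alkynyl C1,C3-diol F4, and TEMPO/PhI(OAc)2 gives the alkynyl C3 aldehyde F5. Ni(cod)2 with the carbene IMes (from IMes·HCl and KOt-Bu; the regiochemistry is ligand-dependent) and Et3SiH in THF at high dilution should give the macrocyclic C3 triethylsilyl ether of 34 F6, by syn addition of hydrogen and the aldehyde carbon across the alkyne with C–C bond formation at the methyl-bearing carbon. Aqueous HF in MeCN then gives 34.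

Step 6. Direct asymmetric alkynylation of the enolisable, β-branched aldehyde 8 with the volatile diyne may stall or give poor facial control at C8. The fallback sets out from 8 and 11 and comes back at 12. It sets C8 by oxidation and catalyst-controlled reduction instead. Lithium pentadiynide (11, n-BuLi, THF, −78 °C) adds to 8 to give the diynol as a C8 epimer mixture F7; Dess–Martin oxidation gives the diynone F8; Noyori transfer hydrogenation with RuCl(p-cymene)[(R,R)-TsDPEN] in i-PrOH should give 12.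

Further compounds
F1 | step 10 | 13-O-(4-methoxybenzyl) analogue of 24 (C8 hydroxyl free) | COc1ccc(COCC2=C([C@@H](O)C[C@H](C)[C@H](O[Si](C)(C)C(C)(C)C)CCO[Si](C)(C)C(C)(C)C)[C@@H](C#CC)OC2=O)cc1
F2 | step 10 | 13-O-(4-methoxybenzyl) analogue of 29 | COc1ccc(COCC2=C([C@@H](OC(=O)/C=C(/C)CO[Si](c3ccccc3)(c3ccccc3)C(C)(C)C)C[C@H](C)[C@H](O[Si](C)(C)C(C)(C)C)CCO[Si](C)(C)C(C)(C)C)[C@@H](C#CC)OC2=O)cc1
F3 | step 10 | 13-hydroxy analogue of 29 | OCC1=C([C@@H](OC(=O)/C=C(/C)CO[Si](c2ccccc2)(c2ccccc2)C(C)(C)C)C[C@H](C)[C@H](O[Si](C)(C)C(C)(C)C)CCO[Si](C)(C)C(C)(C)C)[C@@H](C#CC)OC1=O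
F4 | step 17 | C1,C3-diol of 29 (alkyne kept) | CC(=O)OCC1=C([C@@H](OC(=O)/C=C(/C)CO[Si](c2ccccc2)(c2ccccc2)C(C)(C)C)C[C@H](C)[C@H](O)CCO)[C@@H](C#CC)OC1=O
F5 | step 17 | C3 aldehyde of F4 | CC(=O)OCC1=C([C@@H](OC(=O)/C=C(/C)CO[Si](c2ccccc2)(c2ccccc2)C(C)(C)C)C[C@H](C)[C@H](O)CC=O)[C@@H](C#CC)OC1=O
F6 | step 17 | C3 triethylsilyl ether of 34 (C3 both epimers) | CC(=O)OCC1=C2[C@@H](OC(=O)/C=C(/C)CO[Si](c4ccccc4)(c4ccccc4)C(C)(C)C)C[C@H](C)[C@H](O)CC(O[Si](CC)(CC)CC)/C(C)=C/[C@H]2OC1=O
F7 | step 6 | (8S,9R)-9,11-bis[(tert-butyldimethylsilyl)oxy]-8-methylundeca-2,4-diyn-6-ol (C6 both epimers) | CC#CC#CC(O)C[C@H](C)[C@H](O[Si](C)(C)C(C)(C)C)CCO[Si](C)(C)C(C)(C)C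
F8 | step 6 | (8S,9R)-9,11-bis[(tert-butyldimethylsilyl)oxy]-8-methylundeca-2,4-diyn-6-one | CC#CC#CC(=O)C[C@H](C)[C@H](O[Si](C)(C)C(C)(C)C)CCO[Si](C)(C)C(C)(C)C
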